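**Strategy.** The route rests on cutting the bond between the quaternary ether carbon C2 of the chroman ring and C1′ of the side chain. Both halves meet in a lithiation–borylation: an α-lithiated secondary benzoate (C2 with its methyl, C3, C4 and the arene, a chlorine standing in for ring oxygen O1) captures the complete side chain as a homoallylic neopentyl boronate; stereospecific 1,2-metalate shift forges C2–C1′ and sets the C2 stereocentre, and oxidation in the same pot installs the oxygen that later closes the pyran ring onto C8a. The step exploits C2 as a tertiary carbinol carbon whose configuration can be relayed from (S)-propylene oxide.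

Key step: step 12

Remark on the chemistry: the target is read as the 2S chromanol with a 7′S,8′R diol (the anti diol of an E-configured 7′,8′ unit). Side-chain carbons are numbered C1′ (attached to C2) to C13′.

**Route**

Step 1
Reactants: 1 geraniol
Product: 2 (2R,3R)-2,3-epoxygeraniol
Conditions: Ti(OiPr)4 (cat.), D-(−)-diethyl tartrate (cat.), t-BuOOH, 4 Å MS, CH2Cl2, −20 °C
Reagents that add atoms: tert-butyl hydroperoxide, CC(C)(C)OO
Why: Sharpless asymmetric epoxidation: the allylic hydroxyl binds the titanium tartrate catalyst, so only the 2,3-alkene reacts, and D-(−)-tartrate delivers oxygen to the face that gives the (2R,3R)-epoxide, which defines both future diol carbons.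

Step 2
Reactants: 2 (2R,3R)-2,3-epoxygeraniol
Product: 4 (3S,4R)-4,8-dimethylnona-1,7-diene-3,4-diol, via terminal epoxide 3 (not isolated)
Conditions: Me3S+ I− (5 equiv), n-BuLi (4.8 equiv), THF, −10 °C → rt
Reagents that add atoms: trimethylsulfonium iodide, C[S+](C)C.[I-]
Why: One-pot Payne rearrangement and sulfonium ylide homologation of a 2,3-epoxy alcohol: the C1 alkoxide opens the epoxide at C2 with inversion (C3 untouched), the terminal epoxide is attacked at CH2 by dimethylsulfonium methylide, and the betaine eliminates dimethyl sulfide to the vinyl carbinol, so the 3S,4R anti diol follows from the 2R,3R epoxide.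

Step 3
Reactants: 4 (3S,4R)-4,8-dimethylnona-1,7-diene-3,4-diol
Product: 5 (4S,5R)-4-ethenyl-2,2,5-trimethyl-5-(4-methylpent-3-en-1-yl)-1,3-dioxolane
Conditions: 2,2-dimethoxypropane, PPTS (cat.), CH2Cl2, rt
Reagents that add atoms: 2,2-dimethoxypropane, COC(C)(C)OC
Why: Acid-catalysed acetalisation of the secondary/tertiary 1,2-diol masks both hydroxyls for the organometallic steps without touching either stereocentre.

Step 4
Reactants: 6 pent-3-yn-1-ol
Product: 7 5-bromopent-2-yne
Conditions: CBr4, PPh3, CH2Cl2, 0 °C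
Reagents that add atoms: carbon tetrabromide, BrC(Br)(Br)Br
Why: Appel bromination converts the primary alcohol into the bromide by SN2 displacement of the alkoxyphosphonium ion and leaves the internal alkyne alone.

Step 5
Reactants: 7 5-bromopent-2-yne
Product: 10 5,5-dimethyl-2-(pent-3-yn-1-yl)-1,3,2-dioxaborinane, via pent-3-ynylmagnesium bromide 8 (not isolated), via dimethyl pent-3-ynylboronate 9 (not isolated)
Conditions: Mg, THF, rt; B(OMe)3, −78 °C → rt; aq. NH4Cl; neopentyl glycol, MgSO4, CH2Cl2, rt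
Reagents that add atoms: trimethyl borate, COB(OC)OC; neopentyl glycol, OCC(C)(C)CO
Why: Grignard formation, electrophilic borylation with trimethyl borate and transesterification give the neopentyl glycol boronic ester, the ester type that the later 1,2-metalate rearrangement requires.

Step 6
Reactants: 10 5,5-dimethyl-2-(pent-3-yn-1-yl)-1,3,2-dioxaborinane
Product: 12 2-[(3E)-4-iodopent-3-en-1-yl]-5,5-dimethyl-1,3,2-dioxaborinane, via alkenylzirconocene chloride 11 (not isolated)
Conditions: Cp2Zr(H)Cl (2 equiv), THF, 50 °C; then I2, 0 °C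
Reagents that add atoms: iodine, II
Why: Hydrozirconation–iodination: syn addition of Zr–H to the 2-alkyne, equilibrated with excess Schwartz reagent so that zirconium sits on the methyl-bearing carbon, then iodinolysis with retention, gives the (E)-2-iodoalkene that fixes the C3′=C4′ geometry.

Step 7
Reactants: 5 (4S,5R)-4-ethenyl-2,2,5-trimethyl-5-(4-methylpent-3-en-1-yl)-1,3-dioxolane; 12 2-[(3E)-4-iodopent-3-en-1-yl]-5,5-dimethyl-1,3,2-dioxaborinane
Product: 14 2-{(3E)-4-methyl-6-[(4S,5R)-2,2,5-trimethyl-5-(4-methylpent-3-en-1-yl)-1,3-dioxolan-4-yl]hex-3-en-1-yl}-5,5-dimethyl-1,3,2-dioxaborinane, via B-alkyl-9-BBN 13 (not isolated)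
Conditions: 5, 9-BBN dimer, THF, rt; then 12, Pd(dppf)Cl2 (cat.), AsPh3, Cs2CO3, DMF/H2O, rt
Reagents that add atoms: none
Why: B-alkyl Suzuki–Miyaura coupling: 9-BBN hydroborates only the monosubstituted vinyl group at its terminus, and the borane, not the neopentyl boronic ester, transmetalates to palladium and couples with the alkenyl iodide with retention of the E geometry.

Step 8
Reactants: 15 4-chloro-3,5-dimethylphenol
Product: 16 (4-chloro-3,5-dimethylphenoxy)triisopropylsilane
Conditions: TIPSCl, imidazole, DMF, rt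
Reagents that add atoms: chlorotriisopropylsilane, CC(C)[Si](Cl)(C(C)C)C(C)C
Why: Silylation of the phenol; the bulky triisopropylsilyl ether should withstand s-BuLi and is a poor ortho-directing group.

Step 9
Reactants: 16 (4-chloro-3,5-dimethylphenoxy)triisopropylsilane
Product: 17 [3-(bromomethyl)-4-chloro-5-methylphenoxy]triisopropylsilane
Conditions: NBS (0.95 equiv), AIBN (cat.), PhCF3, reflux
Reagents that add atoms: N-bromosuccinimide, O=C1CCC(=O)N1Br
Why: Wohl–Ziegler radical bromination of one of the two equivalent benzylic methyl groups; a slight deficit of NBS limits dibromination and unreacted 16 is recycled.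

Step 10
Reactants: 17 [3-(bromomethyl)-4-chloro-5-methylphenoxy]triisopropylsilane; 18 (S)-propylene oxide
Product: 20 (2S)-4-[2-chloro-3-methyl-5-(triisopropylsilyloxy)phenyl]butan-2-ol, via benzylic Grignard reagent 19 (not isolated)
Conditions: Mg, Et2O, 0 °C; then CuI (cat.), 18, −30 → 0 °C; aq. NH4Cl
Reagents that add atoms: none
Why: Copper-catalysed epoxide opening at the unsubstituted carbon by the benzylic Grignard reagent (magnesium inserts into the benzylic bromide, not the aryl chloride); the stereocentre of (S)-propylene oxide is carried over unchanged.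

Step 11
Reactants: 20 (2S)-4-[2-chloro-3-methyl-5-(triisopropylsilyloxy)phenyl]butan-2-ol
Product: 21 (2R)-4-[2-chloro-3-methyl-5-(triisopropylsilyloxy)phenyl]butan-2-yl 2,4,6-triisopropylbenzoate
Conditions: 2,4,6-triisopropylbenzoic acid, PPh3, DIAD, THF, 0 °C → rt
Reagents that add atoms: 2,4,6-triisopropylbenzoic acid, CC(C)c1cc(C(C)C)c(C(=O)O)c(C(C)C)c1
Why: Mitsunobu esterification proceeds by SN2 at the carbinol carbon, so the (S)-alcohol gives the (R)-benzoate needed for the key step.

Step 12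
Reactants: 21 (2R)-4-[2-chloro-3-methyl-5-(triisopropylsilyloxy)phenyl]butan-2-yl 2,4,6-triisopropylbenzoate; 14 2-{(3E)-4-methyl-6-[(4S,5R)-2,2,5-trimethyl-5-(4-methylpent-3-en-1-yl)-1,3-dioxolan-4-yl]hex-3-en-1-yl}-5,5-dimethyl-1,3,2-dioxaborinane
Product: 25 (3S,6E)-1-[2-chloro-3-methyl-5-(triisopropylsilyloxy)phenyl]-3,7-dimethyl-9-[(4S,5R)-2,2,5-trimethyl-5-(4-methylpent-3-en-1-yl)-1,3-dioxolan-4-yl]non-6-en-3-ol, via α-lithiated benzoate 22 (not isolated), via lithium boronate complex 23 (not isolated), via tertiary boronic ester 24 (not isolated)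
Conditions: 21 (1.3 equiv), s-BuLi (1.25 equiv), TMEDA (6 equiv), CPME, −60 °C; then 14 (1.0 equiv), −60 → 40 °C; then NaBO3·4H2O, THF/H2O, rt
Reagents that add atoms: sodium perborate, [Na+].[Na+].O[B-]1(O)OO[B-](O)(O)OO1
Why: Lithiation–borylation, the 1,2-metalate rearrangement known for secondary dialkyl 2,4,6-triisopropylbenzoates with primary neopentyl boronic esters: s-BuLi/TMEDA removes the carbinol hydrogen of 21 under direction of the ester carbonyl to give configurationally stable 22, which adds to boron of 14 with retention to give 23. On warming, C1′ migrates from boron to C2 antiperiplanar to the departing benzoate, so the C2–C1′ bond forms with inversion at carbon to give 24 as a single stereoisomer, and perborate then replaces boron by oxygen with retention. No ring is closed in this step. The new fully substituted stereocentre C2 is controlled only by the configuration of 21 (from (S)-propylene oxide, inverted once in step 11), and the resulting 3S carbinol maps onto 2S of the chroman. The step needs α-deprotonation instead of arene or benzylic metalation and attack of 22 at boron only: the carbonyl-directed deprotonation, the absence of hydrogen ortho to chlorine, the weakly directing TIPS ether, a slight deficit of s-BuLi relative to 21, and the inertness of the acetonide and trisubstituted alkenes of 14 should secure this, while perborate is chosen over NaOH/H2O2 to spare the aryl silyl ether.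

Step 13
Reactants: 25 (3S,6E)-1-[2-chloro-3-methyl-5-(triisopropylsilyloxy)phenyl]-3,7-dimethyl-9-[(4S,5R)-2,2,5-trimethyl-5-(4-methylpent-3-en-1-yl)-1,3-dioxolan-4-yl]non-6-en-3-ol
Product: 26 triisopropyl{[(2S)-2,8-dimethyl-2-{(3E)-4-methyl-6-[(4S,5R)-2,2,5-trimethyl-5-(4-methylpent-3-en-1-yl)-1,3-dioxolan-4-yl]hex-3-en-1-yl}chroman-6-yl]oxy}silane
Conditions: Pd(OAc)2 (cat.), t-BuXPhos (cat.), Cs2CO3, toluene, 90 °C
Reagents that add atoms: none
Why: Buchwald–Hartwig-type intramolecular C–O coupling: oxidative addition into the aryl chloride, alkoxide exchange and reductive elimination close the six-membered pyran ring without breaking the C2–O bond, so C2 keeps its configuration, and a tertiary alkoxide cannot undergo β-hydride elimination.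

Step 14
Reactants: 26 triisopropyl{[(2S)-2,8-dimethyl-2-{(3E)-4-methyl-6-[(4S,5R)-2,2,5-trimethyl-5-(4-methylpent-3-en-1-yl)-1,3-dioxolan-4-yl]hex-3-en-1-yl}chroman-6-yl]oxy}silane
Product: 28 (2S)-2-[(3E,7S,8R)-7,8-dihydroxy-4,8,12-trimethyltrideca-3,11-dien-1-yl]-2,8-dimethylchroman-6-ol, via phenol acetonide 27 (not isolated)
Conditions: TBAF, THF (degassed), 0 °C; then AcOH/H2O (4:1), 40 °C
Reagents that add atoms: none
Why: Fluoride cleavage of the aryl silyl ether followed in the same flask by acid-catalysed hydrolysis of the isopropylidene acetal; dilute acetic acid should leave the trisubstituted alkenes and the tertiary ether untouched, and no stereocentre is involved.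

**Compound list**

1 | geraniol, (2E)-3,7-dimethylocta-2,6-dien-1-ol | CC(C)=CCC/C(C)=C/CO | starting material
2 | (2R,3R)-2,3-epoxygeraniol, [(2R,3R)-3-methyl-3-(4-methylpent-3-en-1-yl)oxiran-2-yl]methanol | CC(C)=CCC[C@@]1(C)O[C@@H]1CO | intermediate
3 | (2R)-6-methyl-2-[(2S)-oxiran-2-yl]hept-5-en-2-ol (present as its lithium alkoxide) | CC(C)=CCC[C@@](C)(O)[C@@H]1CO1 | intermediate
4 | (3S,4R)-4,8-dimethylnona-1,7-diene-3,4-diol | CC(C)=CCC[C@@](C)(O)[C@@H](O)C=C | intermediate
5 | (4S,5R)-4-ethenyl-2,2,5-trimethyl-5-(4-methylpent-3-en-1-yl)-1,3-dioxolane | CC(C)=CCC[C@@]1(C)OC(C)(C)O[C@H]1C=C | intermediate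
6 | pent-3-yn-1-ol | CC#CCCO | starting material
7 | 5-bromopent-2-yne | CC#CCCBr | intermediate
8 | pent-3-yn-1-ylmagnesium bromide | CC#CCC[Mg]Br | intermediate
9 | dimethyl pent-3-yn-1-ylboronate | CC#CCCB(OC)OC | intermediate
10 | 5,5-dimethyl-2-(pent-3-yn-1-yl)-1,3,2-dioxaborinane | CC#CCCB1OCC(C)(C)CO1 | intermediate
11 | chlorobis(cyclopentadienyl)[(2E)-5-(5,5-dimethyl-1,3,2-dioxaborinan-2-yl)pent-2-en-2-yl]zirconium | C/C(=C\CCB1OCC(C)(C)CO1)[Zr](Cl)(C1C=CC=C1)C1C=CC=C1 | intermediate
12 | 2-[(3E)-4-iodopent-3-en-1-yl]-5,5-dimethyl-1,3,2-dioxaborinane | I/C(C)=C/CCB1OCC(C)(C)CO1 | intermediate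
13 | 9-{2-[(4S,5R)-2,2,5-trimethyl-5-(4-methylpent-3-en-1-yl)-1,3-dioxolan-4-yl]ethyl}-9-borabicyclo[3.3.1]nonane | CC(C)=CCC[C@@]1(C)OC(C)(C)O[C@H]1CCB1C2CCCC1CCC2 | intermediate
14 | 2-{(3E)-4-methyl-6-[(4S,5R)-2,2,5-trimethyl-5-(4-methylpent-3-en-1-yl)-1,3-dioxolan-4-yl]hex-3-en-1-yl}-5,5-dimethyl-1,3,2-dioxaborinane | CC(C)=CCC[C@@]1(C)OC(C)(C)O[C@H]1CC/C(C)=C/CCB1OCC(C)(C)CO1 | intermediate
15 | 4-chloro-3,5-dimethylphenol | Cc1cc(O)cc(C)c1Cl | starting material
16 | (4-chloro-3,5-dimethylphenoxy)triisopropylsilane | Cc1cc(O[Si](C(C)C)(C(C)C)C(C)C)cc(C)c1Cl | intermediate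
17 | [3-(bromomethyl)-4-chloro-5-methylphenoxy]triisopropylsilane | Cc1cc(O[Si](C(C)C)(C(C)C)C(C)C)cc(CBr)c1Cl | intermediate
18 | (S)-propylene oxide, (2S)-2-methyloxirane | C[C@H]1CO1 | starting material
19 | {[2-chloro-3-methyl-5-(triisopropylsilyloxy)phenyl]methyl}magnesium bromide | Cc1cc(O[Si](C(C)C)(C(C)C)C(C)C)cc(C[Mg]Br)c1Cl | intermediate
20 | (2S)-4-[2-chloro-3-methyl-5-(triisopropylsilyloxy)phenyl]butan-2-ol | C[C@H](O)CCc1cc(O[Si](C(C)C)(C(C)C)C(C)C)cc(C)c1Cl | intermediate
21 | (2R)-4-[2-chloro-3-methyl-5-(triisopropylsilyloxy)phenyl]butan-2-yl 2,4,6-triisopropylbenzoate | C[C@@H](OC(=O)c1c(C(C)C)cc(C(C)C)cc1C(C)C)CCc1cc(O[Si](C(C)C)(C(C)C)C(C)C)cc(C)c1Cl | intermediate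
22 | α-lithiated benzoate: 21 with lithium in place of the carbinol hydrogen, configuration retained | C[C@@]([Li])(OC(=O)c1c(C(C)C)cc(C(C)C)cc1C(C)C)CCc1cc(O[Si](C(C)C)(C(C)C)C(C)C)cc(C)c1Cl | intermediate
23 | lithium boronate complex: the carbanion carbon of 22 bound to boron of 14 | [Li+].C[C@@]([B-]1(CC/C=C(C)/CC[C@@H]2OC(C)(C)O[C@]2(C)CCC=C(C)C)OCC(C)(C)CO1)(OC(=O)c1c(C(C)C)cc(C(C)C)cc1C(C)C)CCc1cc(O[Si](C(C)C)(C(C)C)C(C)C)cc(C)c1Cl | intermediate
24 | tertiary boronic ester: 25 with 5,5-dimethyl-1,3,2-dioxaborinan-2-yl in place of the hydroxyl at C3 (3R by CIP, same spatial arrangement) | CC(C)=CCC[C@@]1(C)OC(C)(C)O[C@H]1CC/C(C)=C/CC[C@](C)(B1OCC(C)(C)CO1)CCc1cc(O[Si](C(C)C)(C(C)C)C(C)C)cc(C)c1Cl | intermediate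
25 | (3S,6E)-1-[2-chloro-3-methyl-5-(triisopropylsilyloxy)phenyl]-3,7-dimethyl-9-[(4S,5R)-2,2,5-trimethyl-5-(4-methylpent-3-en-1-yl)-1,3-dioxolan-4-yl]non-6-en-3-ol | CC(C)=CCC[C@@]1(C)OC(C)(C)O[C@H]1CC/C(C)=C/CC[C@](C)(O)CCc1cc(O[Si](C(C)C)(C(C)C)C(C)C)cc(C)c1Cl | intermediate
26 | triisopropyl{[(2S)-2,8-dimethyl-2-{(3E)-4-methyl-6-[(4S,5R)-2,2,5-trimethyl-5-(4-methylpent-3-en-1-yl)-1,3-dioxolan-4-yl]hex-3-en-1-yl}chroman-6-yl]oxy}silane | CC(C)=CCC[C@@]1(C)OC(C)(C)O[C@H]1CC/C(C)=C/CC[C@@]1(C)CCc2cc(O[Si](C(C)C)(C(C)C)C(C)C)cc(C)c2O1 | intermediate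
27 | (2S)-2,8-dimethyl-2-{(3E)-4-methyl-6-[(4S,5R)-2,2,5-trimethyl-5-(4-methylpent-3-en-1-yl)-1,3-dioxolan-4-yl]hex-3-en-1-yl}chroman-6-ol | CC(C)=CCC[C@@]1(C)OC(C)(C)O[C@H]1CC/C(C)=C/CC[C@@]1(C)CCc2cc(O)cc(C)c2O1 | intermediate
28 | (2S)-2-[(3E,7S,8R)-7,8-dihydroxy-4,8,12-trimethyltrideca-3,11-dien-1-yl]-2,8-dimethylchroman-6-ol (CNP0285617.1) | CC(C)=CCC[C@@](C)(O)[C@@H](O)CC/C(C)=C/CC[C@@]1(C)CCc2cc(O)cc(C)c2O1 | target

**Step count and risks**

Total steps: 14. Longest linear sequence: 7 steps (1, 2, 3, 7, 12, 13, 14). The branches through steps 4–6 and through steps 8–11 are equally long.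

Steps most likely to fail:

1. Step 12. Competing metalation of the arene or benzylic positions, or slow and reversible formation and rearrangement of the congested boronate complex, would waste boronate 14. The fallback sets out from 20, uses the in-situ reagents 8 and 13, and returns at 25; it makes the C2–C1′ bond by carbonyl addition and completes the side chain afterwards. Alcohol 20 is oxidised with Dess–Martin periodinane to 4-[2-chloro-3-methyl-5-(triisopropylsilyloxy)phenyl]butan-2-one F1. Grignard reagent 8 is added to F1 in the presence of a stoichiometric chiral diaminocyclohexane-derived tridentate ligand (ligand-mediated asymmetric Grignard 1,2-addition, toluene, −78 °C) to give (3S)-1-[2-chloro-3-methyl-5-(triisopropylsilyloxy)phenyl]-3-methyloct-6-yn-3-ol F2. Facial discrimination between methyl and arylethyl is expected to be imperfect, so F2 would be upgraded by preparative chiral chromatography. Hydrozirconation–iodination as in step 6 (one extra equivalent of reagent for the free hydroxyl) gives (3S,6E)-1-[2-chloro-3-methyl-5-(triisopropylsilyloxy)phenyl]-7-iodo-3-methyloct-6-en-3-ol F3. B-alkyl Suzuki–Miyaura coupling of F3 with borane 13 under the conditions of step 7 delivers 25.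

2. Step 13. The hindered tertiary alkoxide may fail to undergo C–O reductive elimination at palladium on the doubly ortho-substituted, electron-rich arene, so that reduction of the C–Cl bond competes. The fallback sets out from 25 and returns at 28; it couples hydroxide instead and closes the ring through the quinone, with the C2–O bond never broken. Palladium-catalysed hydroxylation of the aryl chloride (Pd2(dba)3, t-BuXPhos, KOH, dioxane/H2O, 100 °C; the silyl ether is cleaved as well) gives 2-{(3S,6E)-3-hydroxy-3,7-dimethyl-9-[(4S,5R)-2,2,5-trimethyl-5-(4-methylpent-3-en-1-yl)-1,3-dioxolan-4-yl]non-6-en-1-yl}-6-methylbenzene-1,4-diol F4. Ag2O oxidises F4 to the corresponding 2,6-disubstituted 1,4-benzoquinone F5. Trimethyl orthoformate and methanol with catalytic acid let the tertiary hydroxyl add to the neighbouring quinone carbonyl and exchange off the isopropylidene group, giving (2S)-2-[(3E,7S,8R)-7,8-dihydroxy-4,8,12-trimethyltrideca-3,11-dien-1-yl]-8a-methoxy-2,8-dimethyl-2,3,4,8a-tetrahydro-6H-chromen-6-one F6 as a mixture at C8a. Zinc in acetic acid reduces F6 with loss of methanol to 28.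

3. Step 2. In THF the Payne equilibrium of the lithium alkoxide may lie so far towards the trisubstituted epoxide that trapping by the ylide is slow and decomposition competes. The fallback sets out from 1 and returns at 4; it inverts C3 by acid instead of C2 by base and therefore starts from the enantiomeric epoxide. Geraniol 1 is epoxidised with L-(+)-diethyl tartrate to (2S,3S)-2,3-epoxygeraniol F7. Dilute HClO4 in THF/H2O opens F7 at the tertiary carbon with inversion to (2S,3R)-3,7-dimethyloct-6-ene-1,2,3-triol F8. Selective primary sulfonylation (TsCl, Bu2SnO cat., Et3N) gives (2S,3R)-2,3-dihydroxy-3,7-dimethyloct-6-en-1-yl 4-methylbenzenesulfonate F9. Excess dimethylsulfonium methylide closes F9 to epoxide 3 with retention at C2 and homologates it in the same flask to 4.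

Further compounds
F1 | step 12 | 4-[2-chloro-3-methyl-5-(triisopropylsilyloxy)phenyl]butan-2-one | CC(=O)CCc1cc(O[Si](C(C)C)(C(C)C)C(C)C)cc(C)c1Cl
F2 | step 12 | (3S)-1-[2-chloro-3-methyl-5-(triisopropylsilyloxy)phenyl]-3-methyloct-6-yn-3-ol | CC#CCC[C@](C)(O)CCc1cc(O[Si](C(C)C)(C(C)C)C(C)C)cc(C)c1Cl
F3 | step 12 | (3S,6E)-1-[2-chloro-3-methyl-5-(triisopropylsilyloxy)phenyl]-7-iodo-3-methyloct-6-en-3-ol | C/C(I)=C\CC[C@](C)(O)CCc1cc(O[Si](C(C)C)(C(C)C)C(C)C)cc(C)c1Cl
F4 | step 13 | 2-{(3S,6E)-3-hydroxy-3,7-dimethyl-9-[(4S,5R)-2,2,5-trimethyl-5-(4-methylpent-3-en-1-yl)-1,3-dioxolan-4-yl]non-6-en-1-yl}-6-methylbenzene-1,4-diol | CC(C)=CCC[C@@]1(C)OC(C)(C)O[C@H]1CC/C(C)=C/CC[C@](C)(O)CCc1cc(O)cc(C)c1O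
F5 | step 13 | 2-{(3S,6E)-3-hydroxy-3,7-dimethyl-9-[(4S,5R)-2,2,5-trimethyl-5-(4-methylpent-3-en-1-yl)-1,3-dioxolan-4-yl]non-6-en-1-yl}-6-methylcyclohexa-2,5-diene-1,4-dione | CC(C)=CCC[C@@]1(C)OC(C)(C)O[C@H]1CC/C(C)=C/CC[C@](C)(O)CCC1=CC(=O)C=C(C)C1=O
F6 | step 13 | (2S)-2-[(3E,7S,8R)-7,8-dihydroxy-4,8,12-trimethyltrideca-3,11-dien-1-yl]-8a-methoxy-2,8-dimethyl-2,3,4,8a-tetrahydro-6H-chromen-6-one (both C8a epimers) | COC12O[C@@](C)(CC/C=C(C)/CC[C@H](O)[C@](C)(O)CCC=C(C)C)CCC1=CC(=O)C=C2C
F7 | step 2 | (2S,3S)-2,3-epoxygeraniol | CC(C)=CCC[C@]1(C)O[C@H]1CO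
F8 | step 2 | (2S,3R)-3,7-dimethyloct-6-ene-1,2,3-triol | CC(C)=CCC[C@@](C)(O)[C@@H](O)CO
F9 | step 2 | (2S,3R)-2,3-dihydroxy-3,7-dimethyloct-6-en-1-yl 4-methylbenzenesulfonate | CC(C)=CCC[C@@](C)(O)[C@@H](O)COS(=O)(=O)c1ccc(C)cc1
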